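**Retrosynthetic overview**
- Feature: the cyclohexane ring C3a–C4–C5–C6–C7–C7a of the hydrindane. The adjacent C3a (quaternary, Me) and C7a (H) carry trans carbon arms (C3, C1) and are flanked by the heteroatom-bearing C4 (Br) and C7 (OH). This is the pattern of a [4+2] adduct of the (E)-2-methyl-2-enal 4 and the (E,E)-1,4-diacetoxybutadiene 5; the disconnection is C3a–C4 and C7–C7a.
- Ring order: first this six-membered ring by catalytic enantioselective Diels–Alder reaction (step 3); then the five-membered ring by aldol closure C1–C2 after a one-carbon extension of the formyl arm (step 17); ring A last, its olefin geometry and quaternary carbon by Ireland–Claisen rearrangement (step 22) and the ring itself by enolate alkylation (step 25).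
- Heteroatoms: both cycloaddition oxygens are re-set. C7 goes through the ketone and MeCeCl2 (axial OH). C4 goes through the ketone, the bromoalkene and a radical hydrogenation (equatorial Br, no substitution at this neopentyl carbon). The ring A bromide comes from CBS reduction and Appel inversion.

Key step: step 3

**Remarks**
- Locants from compound 6 on follow the hydrindane of the target: ring carbons C3a (Me), C4, C5, C6, C7, C7a; five-ring carbons C1, C2, C3; C1′ is the exocyclic olefinic CH; ring A is C1″ (=C), C2″ (CH2), C3″ (CMe2), C4″ (CHBr), C5″, C6″. α is the face of the C3a methyl group, β the face of H-7a. TBS = tert-butyldimethylsilyl, TES = triethylsilyl.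
- Assumption: the catalyst of step 3 is taken from (S)-α,α-diphenylprolinol, following the usual binding model for 2-substituted enals (attack on the Cα Re face); if the other face were preferred, the (R)-catalyst would be used with no other change.
- Assumption: 1, 3, 5 and 23 are taken as purchased.

**Route**

Step 1
Reactants: 1 3-(TBSO)propan-1-ol
Product: 2 3-(TBSO)propanal
Conditions: TEMPO (cat.), PhI(OAc)2, CH2Cl2, rt
Reagents that add atoms: none
Why: TEMPO/PhI(OAc)2 oxidation of the primary alcohol stops at the aldehyde and leaves the silyl ether intact.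

Step 2
Reactants: 2 3-(TBSO)propanal; 3 2-(triphenylphosphoranylidene)propanal
Product: 4 (E)-5-(TBSO)-2-methylpent-2-enal
Conditions: toluene, 90 °C
Reagents that add atoms: none
Why: Wittig olefination with the stabilised formyl ylide gives the trisubstituted enal with the (E) geometry (CHO trans to the chain) that later fixes the C3a/C7a relation.

Step 3
Reactants: 4 (E)-5-(TBSO)-2-methylpent-2-enal; 5 (1E,3E)-buta-1,3-diene-1,4-diyl diacetate
Product: 6 formyl-endo cyclohex-5-ene adduct (3aβ-CHO; 3aα-Me; 4β-OAc; 7β-OAc; 7aα-CH2CH2OTBS)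
Conditions: (S)-o-tolyl-oxazaborolidine from (S)-α,α-diphenylprolinol (20 mol%), Tf2NH (20 mol%), 5 (2 equiv), CH2Cl2, −78 → −20 °C
Reagents that add atoms: none
Why: The protonated oxazaborolidine binds the formyl oxygen of 4, and the formyl C–H···O contact to the ring oxygen holds the s-trans enal over the carbinol aryl group, so that 5 reaches only the open (Cα-Re) face and the σ-bonds C3a–C4 and C7–C7a form in one concerted, asynchronous, suprafacial [4+2] step. The closest known reaction type is the oxazaborolidinium-catalysed Diels–Alder reaction of 2-substituted and (E)-2,3-disubstituted enals with acyclic dienes. The cyclohexene ring is closed by intermolecular cycloaddition, both ring bonds in the same step, and there is no regiochemical question because the diene is symmetrically substituted. C3a and C7a take their relative configuration (CHO and chain trans, Me and chain cis) from the E geometry of the enal and their absolute configuration from the catalyst; C4 and C7 take theirs from the E,E geometry of the diene (acetates cis to each other) and from the formyl-endo transition state (acetates cis to CHO). The step needs π-facial selectivity, which rests on the α-methyl-substituted formyl group that the catalyst recognises, and retention of the enal geometry, which the concerted mechanism gives; the endo preference only serves step 6, since C7 and C4 are re-set later (steps 7–8 and 9–13).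

Step 4
Reactants: 6 formyl-endo cyclohex-5-ene adduct
Product: 7 saturated diacetate aldehyde (5,6-dihydro-6)
Conditions: H2 (1 atm), Rh/Al2O3 (5% Rh), EtOAc, rt
Reagents that add atoms: none
Why: Catalytic hydrogenation of the cis-disubstituted ring olefin, with Rh on alumina chosen because it saturates allylic acetates without hydrogenolysis and leaves the hindered aldehyde alone; no stereocentre is formed.

Step 5
Reactants: 7 saturated diacetate aldehyde
Product: 8 3a-vinyl diacetate
Conditions: Ph3PCH3Br, KHMDS, THF, 0 °C; then 7, −78 → 0 °C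
Reagents that add atoms: methyltriphenylphosphonium bromide, C[P+](c1ccccc1)(c1ccccc1)c1ccccc1.[Br-], as its ylide C=P(c1ccccc1)(c1ccccc1)c1ccccc1
Why: Wittig methylenation of the non-enolisable neopentyl aldehyde; the vinyl group is the latent C3–C2 unit and, unlike an aldehyde or an enol ether, survives steps 6–11.

Step 6
Reactants: 8 3a-vinyl diacetate
Product: 9 7β-alcohol 4β-acetate
Conditions: K2CO3 (cat.), MeOH, 0 °C, stopped at the monoacetate
Reagents that add atoms: none
Why: Base-catalysed transesterification should cleave the equatorial C7 acetate (beside a tertiary carbon) well before the axial, neopentyl C4 acetate (beside the quaternary C3a), the same rate order as for equatorial versus hindered axial acetates of steroids.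

Step 7
Reactants: 9 7β-alcohol 4β-acetate
Product: 10 7-ketone 4β-acetate
Conditions: Dess–Martin periodinane, pyridine, CH2Cl2, 0 °C → rt
Reagents that add atoms: none
Why: Dess–Martin oxidation under non-basic conditions gives the C7 ketone without epimerising the adjacent C7a.

Step 8
Reactants: 10 7-ketone 4β-acetate
Product: 11 4β,7α-diol with 7β-methyl
Conditions: MeLi, CeCl3 (5 equiv each), THF, −78 °C; then 10, −78 → 0 °C
Reagents that add atoms: methyllithium, [Li]C, used as dichloro(methyl)cerium, C[Ce](Cl)Cl
Why: Organocerium addition: the non-basic reagent adds to the enolisable ketone from the equatorial β side because the axial α path is closed by the 1,3-diaxial C3a methyl group, which sets C7 (Me β, OH α), and on warming the excess reagent adds twice to the hindered acetate and frees the C4 alcohol.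

Step 9
Reactants: 11 4β,7α-diol with 7β-methyl
Product: 12 4-ketone (7α-OH; 7β-Me)
Conditions: Dess–Martin periodinane, pyridine, CH2Cl2, rt
Reagents that add atoms: none
Why: Dess–Martin oxidation of the hindered secondary C4 alcohol (the tertiary C7 alcohol cannot react) deliberately erases the C4 centre, so that bromine can be brought in without a substitution at this neopentyl carbon.

Step 10
Reactants: 12 4-ketone
Product: 13 C4 hydrazone
Conditions: N2H4·H2O (excess), Et3N, EtOH, 80 °C, under argon
Reagents that add atoms: hydrazine, NN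
Why: Hydrazone formation of a ketone next to a quaternary carbon, as with 17-keto steroids; excess hydrazine prevents azine formation and the inert atmosphere prevents diimide reduction of the vinyl group.

Step 11
Reactants: 13 C4 hydrazone
Product: 14 4-bromo-4-ene (3a-vinyl)
Conditions: NBS (2.2 equiv), pyridine, 0 °C → rt
Reagents that add atoms: N-bromosuccinimide, O=C1CCC(=O)N1Br
Why: Barton hydrazone halogenation: the diazo intermediate takes up Br+, loses N2, and the α-bromo cation can lose a proton only from C5, so the 4-bromo-4-ene forms regiospecifically.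

Step 12
Reactants: 14 4-bromo-4-ene (3a-vinyl)
Product: 16 primary alcohol (3a-CH2CH2OH; 4-bromo-4-ene), via B-alkyl-9-BBN adduct 15 (not isolated)
Conditions: 9-BBN, THF, 0 → 50 °C; then NaOH, H2O2, H2O, 0 °C
Reagents that add atoms: hydrogen peroxide, OO; 9-borabicyclo[3.3.1]nonane, B1C2CCCC1CCC2 (its atoms stay only in 15)
Why: Hydroboration–oxidation: 9-BBN adds to the terminal vinyl group, boron on the end carbon, far faster than to the deactivated trisubstituted bromoalkene, and alkaline peroxide gives the primary C2 alcohol.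

Step 13
Reactants: 16 primary alcohol (4-bromo-4-ene)
Product: 17 4α-bromide (saturated)
Conditions: Mn(dpm)3 (10 mol%; dpm = dipivaloylmethanate), PhSiH3, t-BuOOH, i-PrOH, rt
Reagents that add atoms: none
Why: Mn-catalysed hydrogen-atom-transfer hydrogenation, a reaction type known to reduce haloalkenes without loss of halogen: H• adds to C5, and the α-bromo radical at C4 takes its second hydrogen axially from the β face, anti to the axial C3a methyl group, so bromine ends equatorial (α).

Step 14
Reactants: 17 4α-bromide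
Product: 18 tris-TBS ether
Conditions: TBSOTf (3 equiv), 2,6-lutidine, CH2Cl2, 0 °C → rt
Reagents that add atoms: tert-butyldimethylsilyl triflate, CC(C)(C)[Si](C)(C)OS(=O)(=O)C(F)(F)F
Why: Silyl triflate silylation covers the primary C2 hydroxyl and the hindered tertiary C7 hydroxyl at once; the tertiary silyl ether is needed so that the later C1′ aldehyde cannot close a lactol on O7.

Step 15
Reactants: 18 tris-TBS ether
Product: 19 diol (two primary OH; 7α-OTBS)
Conditions: camphorsulfonic acid (10 mol%), MeOH/CH2Cl2, 0 °C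
Reagents that add atoms: none
Why: Acid-catalysed methanolysis removes primary TBS ethers far faster than the hindered tertiary one, so only the two arm hydroxyls are released.

Step 16
Reactants: 19 diol
Product: 20 dialdehyde
Conditions: Dess–Martin periodinane (2.6 equiv), pyridine, CH2Cl2, rt
Reagents that add atoms: none
Why: Twofold Dess–Martin oxidation gives the 1,6-dialdehyde under conditions that neither enolise it nor disturb the bromide.

Step 17
Reactants: 20 dialdehyde
Product: 21 aldol (trans-hydrindane; 1β-CHO; 2β-OH)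
Conditions: (S)-proline (30 mol%), DMSO, rt
Reagents that add atoms: none
Why: Proline-catalysed intramolecular 5-enolexo aldol reaction: the enamine should form and react on the C1 arm (CH2 on the tertiary C7a) rather than on the neopentyl C3 arm, C1 adds to the C2 carbonyl with its oxygen turned to the β face away from the angular methyl group (C2 set), and the enolisable C1 settles with the formyl group pseudo-equatorial, β and anti to the substituted C7 (C1 set under thermodynamic control).

Step 18
Reactants: 21 aldol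
Product: 22 2β-OTBS aldehyde
Conditions: TBSOTf, 2,6-lutidine, CH2Cl2, −78 °C
Reagents that add atoms: tert-butyldimethylsilyl triflate, CC(C)(C)[Si](C)(C)OS(=O)(=O)C(F)(F)F
Why: Silylation with the silyl triflate at −78 °C traps the β-hydroxy aldehyde before retro-aldol cleavage or dehydration can set in.

Step 19
Reactants: 23 2-bromoprop-2-en-1-ol
Product: 24 [(2-bromoprop-2-en-1-yl)oxy]triethylsilane
Conditions: TESCl, imidazole, CH2Cl2, 0 °C
Reagents that add atoms: chlorotriethylsilane, CC[Si](Cl)(CC)CC
Why: Routine silylation of a primary allylic alcohol; the triethylsilyl group is chosen because it can later be removed in the presence of the TBS ethers.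

Step 20
Reactants: 22 2β-OTBS aldehyde; 24 [(2-bromoprop-2-en-1-yl)oxy]triethylsilane
Product: 25 allylic alcohol (both C1′ epimers)
Conditions: CrCl2 (4 equiv), NiCl2 (2 mol%), DMSO, rt
Reagents that add atoms: none
Why: Nozaki–Hiyama–Kishi coupling: the alkenylchromium species formed from 24 adds to the aldehyde under non-basic conditions, so the enolisable C1 and the β-silyloxy group are safe and the alkyl bromide is not touched; the new carbinol centre is a mixture that is destroyed in step 22.

Step 21
Reactants: 25 allylic alcohol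
Product: 26 allylic isobutyrate
Conditions: isobutyric anhydride, Et3N, DMAP (cat.), CH2Cl2, rt
Reagents that add atoms: isobutyric anhydride, CC(C)C(=O)OC(=O)C(C)C
Why: DMAP-catalysed acylation of the secondary allylic alcohol installs the isobutyrate that carries the future C3″ and C4″.

Step 22
Reactants: 26 allylic isobutyrate
Product: 29 (Z)-pent-4-enoic acid (2,2-dimethyl; 4-CH2OTES; 5-hydrindan-1β-yl), via silyl ketene acetal 27 (not isolated), via trimethylsilyl ester 28 (not isolated)
Conditions: LDA, THF, −78 °C; TMSCl, Et3N; −78 → 60 °C; then H2O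
Reagents that add atoms: chlorotrimethylsilane, C[Si](C)(C)Cl (its atoms stay only in 27 and 28)
Why: Ireland–Claisen rearrangement: the silyl ketene acetal rearranges through a chair in which the hydrindanyl group on the carbinol carbon sits equatorial (an axial group would clash with the silyloxy group), so that both carbinol epimers give the olefin with C1 trans to the new CH2–CMe2 bond, and the quaternary C3″ is made in the same step.

Step 23
Reactants: 29 (Z)-pent-4-enoic acid
Product: 31 hydroxy methyl ketone, via triethylsilyl ether ketone 30 (not isolated)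
Conditions: MeLi (4 equiv), Et2O, 0 °C → rt; then poured into 1 M HCl/THF, 0 °C
Reagents that add atoms: methyllithium, [Li]C
Why: Methyllithium adds to the lithium carboxylate and stops at the gem-diolate, which gives the methyl ketone on acidic work-up, the same acid cleaving the primary triethylsilyl ether while the TBS ethers and the equatorial neopentyl bromide are left.

Step 24
Reactants: 31 hydroxy methyl ketone
Product: 32 allylic bromide
Conditions: CBr4, PPh3, 2,6-lutidine, CH2Cl2, 0 °C
Reagents that add atoms: carbon tetrabromide, BrC(Br)(Br)Br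
Why: Appel bromination of the primary allylic alcohol at 0 °C proceeds by direct SN2 attack on the oxyphosphonium ion, without allylic transposition.

Step 25
Reactants: 32 allylic bromide
Product: 33 ring A ketone (4″-oxo; E-olefin)
Conditions: KHMDS (1.1 equiv), THF (high dilution), −78 → 0 °C
Reagents that add atoms: none
Why: Intramolecular ketone-enolate alkylation: the methyl ketone can enolise on one side only, and 6-(enolendo)-exo-tet C-alkylation at the primary allylic bromide closes ring A by SN2 displacement, which leaves the olefin geometry untouched.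

Step 26
Reactants: 33 ring A ketone
Product: 34 (4″R)-alcohol
Conditions: (S)-Me-CBS oxazaborolidine (0.5 equiv), catecholborane, toluene, −78 → −30 °C
Reagents that add atoms: none
Why: Corey–Bakshi–Shibata reduction: the (S)-oxazaborolidine tells the quaternary C3″ flank (large) from the C5″ methylene (small) and should give the (4″R)-alcohol under catalyst control, the hydrindane being too far away to interfere; catecholborane is the hydride source because it does not hydroborate the trisubstituted olefin at low temperature.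

Step 27
Reactants: 34 (4″R)-alcohol
Product: 35 bis-TBS ether of the target
Conditions: CBr4, P(n-C8H17)3, toluene, 0 → 70 °C
Reagents that add atoms: carbon tetrabromide, BrC(Br)(Br)Br
Why: Appel reaction in its trialkylphosphine/CBr4 variant, the one used for neopentyl alcohols: bromide displaces the oxyphosphonium group with inversion, (4″R)-alcohol to (4″S)-bromide, the monocyclic ring being free to adopt the conformer with an axial leaving group.

Step 28
Reactants: 35 bis-TBS ether of the target
Product: 36 target
Conditions: HF (48% aq.), MeCN, 0 °C → rt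
Reagents that add atoms: none
Why: Cleavage of the secondary and the tertiary TBS ether by HF under acidic conditions, which avoids the E2 elimination that a basic fluoride could cause at the secondary bromides.

**Compound list**
1 | 3-[(tert-butyldimethylsilyl)oxy]propan-1-ol | OCCCO[Si](C)(C)C(C)(C)C | starting material
2 | 3-[(tert-butyldimethylsilyl)oxy]propanal | O=CCCO[Si](C)(C)C(C)(C)C | intermediate
3 | 2-(triphenylphosphoranylidene)propanal | CC(C=O)=P(c1ccccc1)(c1ccccc1)c1ccccc1 | starting material
4 | (E)-5-[(tert-butyldimethylsilyl)oxy]-2-methylpent-2-enal | O=C/C(C)=C/CCO[Si](C)(C)C(C)(C)C | intermediate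
5 | (1E,3E)-buta-1,3-diene-1,4-diyl diacetate | CC(=O)O/C=C/C=C/OC(C)=O | starting material
6 | formyl-endo adduct: cyclohex-5-ene with 3aβ-formyl, 3aα-methyl, 4β- and 7β-acetoxy and 7aα-[2-(TBSO)ethyl] (H-7a β) | O=C[C@]1(C)[C@H](OC(C)=O)C=C[C@H](OC(C)=O)[C@H]1CCO[Si](C)(C)C(C)(C)C | intermediate
7 | 5,6-dihydro derivative of 6 (saturated ring, substituents unchanged) | O=C[C@]1(C)[C@H](OC(C)=O)CC[C@H](OC(C)=O)[C@H]1CCO[Si](C)(C)C(C)(C)C | intermediate
8 | 3aβ-vinyl analogue of 7 (CH=CH2 in place of CHO; 4β,7β-diacetate) | C=C[C@]1(C)[C@H](OC(C)=O)CC[C@H](OC(C)=O)[C@H]1CCO[Si](C)(C)C(C)(C)C | intermediate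
9 | 7β-alcohol 4β-acetate (3aβ-vinyl, 3aα-methyl, 7aα-[2-(TBSO)ethyl]) | C=C[C@]1(C)[C@H](OC(C)=O)CC[C@H](O)[C@H]1CCO[Si](C)(C)C(C)(C)C | intermediate
10 | 7-ketone 4β-acetate | C=C[C@]1(C)[C@H](OC(C)=O)CCC(=O)[C@H]1CCO[Si](C)(C)C(C)(C)C | intermediate
11 | 4β,7α-diol with 7β-methyl (tertiary C7 alcohol axial) | C=C[C@]1(C)[C@H](O)CC[C@@](C)(O)[C@H]1CCO[Si](C)(C)C(C)(C)C | intermediate
12 | 4-ketone with 7α-hydroxy and 7β-methyl | C=C[C@]1(C)C(=O)CC[C@@](C)(O)[C@H]1CCO[Si](C)(C)C(C)(C)C | intermediate
13 | hydrazone of 12 at C4 | C=C[C@]1(C)C(=NN)CC[C@@](C)(O)[C@H]1CCO[Si](C)(C)C(C)(C)C | intermediate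
14 | 4-bromocyclohex-4-ene (C4=C5) with 3aβ-vinyl, 7α-hydroxy, 7β-methyl | C=C[C@]1(C)C(Br)=CC[C@@](C)(O)[C@H]1CCO[Si](C)(C)C(C)(C)C | intermediate
15 | B-alkyl-9-BBN adduct of 14 (boron on C2 of the C3–C2 arm) | C1CC2CCCC(C1)B2CC[C@]1(C)C(Br)=CC[C@@](C)(O)[C@H]1CCO[Si](C)(C)C(C)(C)C | intermediate
16 | primary alcohol: 3aβ-(2-hydroxyethyl)-4-bromocyclohex-4-ene, 7α-hydroxy, 7β-methyl, 7aα-[2-(TBSO)ethyl] | OCC[C@]1(C)C(Br)=CC[C@@](C)(O)[C@H]1CCO[Si](C)(C)C(C)(C)C | intermediate
17 | 4α-bromide (equatorial Br), 3aβ-(2-hydroxyethyl), 7α-hydroxy, 7β-methyl | OCC[C@]1(C)[C@@H](Br)CC[C@@](C)(O)[C@H]1CCO[Si](C)(C)C(C)(C)C | intermediate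
18 | tris-TBS ether of 17 (both arm oxygens and O7) | CC(C)(C)[Si](C)(C)OCC[C@]1(C)[C@@H](Br)CC[C@@](C)(O[Si](C)(C)C(C)(C)C)[C@H]1CCO[Si](C)(C)C(C)(C)C | intermediate
19 | diol: 3aβ- and 7aα-(2-hydroxyethyl) arms, 4α-Br, 7α-OTBS, 7β-Me | OCC[C@]1(C)[C@@H](Br)CC[C@@](C)(O[Si](C)(C)C(C)(C)C)[C@H]1CCO | intermediate
20 | dialdehyde: 3aβ- and 7aα-(2-oxoethyl) arms, 4α-Br, 7α-OTBS, 7β-Me | O=CC[C@]1(C)[C@@H](Br)CC[C@@](C)(O[Si](C)(C)C(C)(C)C)[C@H]1CC=O | intermediate
21 | aldol: trans-hydrindane-1β-carbaldehyde with 2β-OH, 3aα-Me, 4α-Br, 7β-Me, 7α-OTBS, 7aβ-H | O=C[C@@H]1[C@H](O)C[C@]2(C)[C@@H](Br)CC[C@@](C)(O[Si](C)(C)C(C)(C)C)[C@@H]12 | intermediate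
22 | 2β-OTBS ether of 21 | O=C[C@@H]1[C@H](O[Si](C)(C)C(C)(C)C)C[C@]2(C)[C@@H](Br)CC[C@@](C)(O[Si](C)(C)C(C)(C)C)[C@@H]12 | intermediate
23 | 2-bromoprop-2-en-1-ol | C=C(Br)CO | starting material
24 | [(2-bromoprop-2-en-1-yl)oxy]triethylsilane | C=C(Br)CO[Si](CC)(CC)CC | intermediate
25 | allylic alcohol: 1β-[1-hydroxy-2-(TESO-methyl)prop-2-en-1-yl]hydrindane, both C1′ epimers; rest as 22 | C=C(CO[Si](CC)(CC)CC)C(O)[C@@H]1[C@H](O[Si](C)(C)C(C)(C)C)C[C@]2(C)[C@@H](Br)CC[C@@](C)(O[Si](C)(C)C(C)(C)C)[C@@H]12 | intermediate
26 | isobutyrate of 25 | C=C(CO[Si](CC)(CC)CC)C(OC(=O)C(C)C)[C@@H]1[C@H](O[Si](C)(C)C(C)(C)C)C[C@]2(C)[C@@H](Br)CC[C@@](C)(O[Si](C)(C)C(C)(C)C)[C@@H]12 | intermediate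
27 | trimethylsilyl ketene acetal of 26 | CC(C)=C(O[Si](C)(C)C)OC(C(=C)CO[Si](CC)(CC)CC)[C@@H]1[C@H](O[Si](C)(C)C(C)(C)C)C[C@]2(C)[C@@H](Br)CC[C@@](C)(O[Si](C)(C)C(C)(C)C)[C@@H]12 | intermediate
28 | trimethylsilyl ester of 29 | C[Si](C)(C)OC(=O)C(C)(C)C/C(CO[Si](CC)(CC)CC)=C/[C@@H]1[C@H](O[Si](C)(C)C(C)(C)C)C[C@]2(C)[C@@H](Br)CC[C@@](C)(O[Si](C)(C)C(C)(C)C)[C@@H]12 | intermediate
29 | (Z)-2,2-dimethyl-4-(TESO-methyl)-5-(hydrindan-1β-yl)pent-4-enoic acid (hydrindane as in 22; C1 trans to the CH2–CMe2 carbon) | OC(=O)C(C)(C)C/C(CO[Si](CC)(CC)CC)=C/[C@@H]1[C@H](O[Si](C)(C)C(C)(C)C)C[C@]2(C)[C@@H](Br)CC[C@@](C)(O[Si](C)(C)C(C)(C)C)[C@@H]12 | intermediate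
30 | (Z)-3,3-dimethyl-5-(TESO-methyl)-6-(hydrindan-1β-yl)hex-5-en-2-one | CC(=O)C(C)(C)C/C(CO[Si](CC)(CC)CC)=C/[C@@H]1[C@H](O[Si](C)(C)C(C)(C)C)C[C@]2(C)[C@@H](Br)CC[C@@](C)(O[Si](C)(C)C(C)(C)C)[C@@H]12 | intermediate
31 | (Z)-5-(hydroxymethyl)-3,3-dimethyl-6-(hydrindan-1β-yl)hex-5-en-2-one | CC(=O)C(C)(C)C/C(CO)=C/[C@@H]1[C@H](O[Si](C)(C)C(C)(C)C)C[C@]2(C)[C@@H](Br)CC[C@@](C)(O[Si](C)(C)C(C)(C)C)[C@@H]12 | intermediate
32 | (Z)-5-(bromomethyl)-3,3-dimethyl-6-(hydrindan-1β-yl)hex-5-en-2-one | CC(=O)C(C)(C)C/C(CBr)=C/[C@@H]1[C@H](O[Si](C)(C)C(C)(C)C)C[C@]2(C)[C@@H](Br)CC[C@@](C)(O[Si](C)(C)C(C)(C)C)[C@@H]12 | intermediate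
33 | ring A ketone: (E)-1β-[(3″,3″-dimethyl-4″-oxocyclohexylidene)methyl]hydrindane, 2β,7α-bis-OTBS, 4α-Br | CC1(C)C/C(=C/[C@@H]2[C@H](O[Si](C)(C)C(C)(C)C)C[C@]3(C)[C@@H](Br)CC[C@@](C)(O[Si](C)(C)C(C)(C)C)[C@@H]23)CCC1=O | intermediate
34 | (4″R)-alcohol of 33 | CC1(C)C/C(=C/[C@@H]2[C@H](O[Si](C)(C)C(C)(C)C)C[C@]3(C)[C@@H](Br)CC[C@@](C)(O[Si](C)(C)C(C)(C)C)[C@@H]23)CC[C@H]1O | intermediate
35 | 2β,7α-bis-TBS ether of the target ((4″S)-bromide) | CC1(C)C/C(=C/[C@@H]2[C@H](O[Si](C)(C)C(C)(C)C)C[C@]3(C)[C@@H](Br)CC[C@@](C)(O[Si](C)(C)C(C)(C)C)[C@@H]23)CC[C@@H]1Br | intermediate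
36 | (E)-1β-{[(4″S)-4″-bromo-3″,3″-dimethylcyclohexylidene]methyl}-4α-bromo-3aα,7β-dimethyl-trans-hydrindane-2β,7α-diol | CC1(C)C/C(=C/[C@@H]2[C@H](O)C[C@]3(C)[C@@H](Br)CC[C@@](C)(O)[C@@H]23)CC[C@@H]1Br | target

**Totals**
Total step count: 28. Longest linear sequence: 27 steps (steps 1–18 and 20–28).

**Steps most likely to fail**

Step 3. The acetoxy-deactivated diene may add too slowly to the α,β-disubstituted enal at the temperatures the chiral cation tolerates, so that catalyst decay and an unselective background reaction erode the facial selectivity. Fallback, setting out from 4 and 5: the same cycloaddition is run without a chiral catalyst (Me2AlCl, CH2Cl2, −40 °C, or neat under 12 kbar) to give the racemic formyl-endo adduct F1. F1 is condensed with (1R,2R)-N,N′-dimethyl-1,2-diphenylethane-1,2-diamine (4 Å sieves, Et2O, rt) to two diastereomeric imidazolidines, the aminal of the wanted enantiomer F2 and the aminal of the mirror-image adduct F3, which are separated on silica. Mild hydrolysis of F2 (5% aq. citric acid, Et2O) returns the route to 6.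

Step 17. The β-hydroxy aldehyde may lose water to the enal under the amine conditions, or the enamine may attack the α face of the C2 carbonyl and give the C2 epimer. Fallback, setting out from 20: the dehydration is made deliberate (dibenzylammonium trifluoroacetate, toluene, 50 °C), closing the same C1–C2 bond to the cyclopentene-1-carbaldehyde F4. Copper-catalysed conjugate borylation (CuCl, NaOt-Bu, DPEphos, B2pin2, MeOH, THF) should put boron on C2 from the β face, anti to the angular methyl group, giving the β-boryl aldehyde F5. Oxidation of the C–B bond with retention (NaBO3·4H2O, THF/H2O) returns the route to 21.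

Step 27. Substitution at the neopentyl carbinol carbon is slow, so ionisation of the oxyphosphonium ion with methyl shift, or elimination, may overtake displacement. Fallback, setting out from 34: activation and displacement are separated. The alcohol is converted into the isolable triflate F6 (Tf2O, 2,6-di-tert-butyl-4-methylpyridine, CH2Cl2, −40 °C), and F6 is treated with a soluble bromide in a non-ionising medium (Bu4NBr, toluene, rt), which should give SN2 inversion and return the route to 35.

**Further compounds**
F1 | step 3 | racemic formyl-endo adduct (6 and its mirror image) | O=C[C@]1(C)[C@H](OC(C)=O)C=C[C@H](OC(C)=O)[C@H]1CCO[Si](C)(C)C(C)(C)C.O=C[C@@]1(C)[C@@H](OC(C)=O)C=C[C@@H](OC(C)=O)[C@@H]1CCO[Si](C)(C)C(C)(C)C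
F2 | step 3 | (4R,5R)-1,3-dimethyl-4,5-diphenylimidazolidin-2-yl aminal of 6 (imidazolidine C2 in place of the formyl carbon) | CN1[C@H](c2ccccc2)[C@@H](c2ccccc2)N(C)C1[C@]1(C)[C@H](OC(C)=O)C=C[C@H](OC(C)=O)[C@H]1CCO[Si](C)(C)C(C)(C)C
F3 | step 3 | (4R,5R)-1,3-dimethyl-4,5-diphenylimidazolidin-2-yl aminal of the mirror image of 6 | CN1[C@H](c2ccccc2)[C@@H](c2ccccc2)N(C)C1[C@@]1(C)[C@@H](OC(C)=O)C=C[C@@H](OC(C)=O)[C@@H]1CCO[Si](C)(C)C(C)(C)C
F4 | step 17 | trans-hydrind-1-ene-1-carbaldehyde (C1=C2) with 3aα-Me, 4α-Br, 7β-Me, 7α-OTBS, 7aβ-H | O=CC1=CC[C@]2(C)[C@@H](Br)CC[C@@](C)(O[Si](C)(C)C(C)(C)C)[C@@H]12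
F5 | step 17 | 2β-(pinacolatoboryl)-trans-hydrindane-1β-carbaldehyde, rest as 21 | O=C[C@@H]1[C@H](B2OC(C)(C)C(C)(C)O2)C[C@]2(C)[C@@H](Br)CC[C@@](C)(O[Si](C)(C)C(C)(C)C)[C@@H]12
F6 | step 27 | (4″R)-triflate of 34 | CC1(C)C/C(=C/[C@@H]2[C@H](O[Si](C)(C)C(C)(C)C)C[C@]3(C)[C@@H](Br)CC[C@@](C)(O[Si](C)(C)C(C)(C)C)[C@@H]23)CC[C@H]1OS(=O)(=O)C(F)(F)F
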